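The route builds ring A of the 4-hydroxyphenyl flavone (double-primed half) last. It is laid across the C4a''–C8a'' edge that this ring shares with an already complete pyranone ring C. Ring A is a phloroglucinol with oxygens at C5'' and C7'' and the other flavone at C6'', so its four remaining carbons map onto an acetoacetate-derived diene. One operation joins the diene CH2 terminus to C8a'' and the ester carbon to C4a'', expels HBr and methanol, and gives the aromatic 5'',7''-diol with the C8–C6'' biaryl bond already in place. The precursors are a 2-(flavon-8-yl)-1-methoxy-1,3-bis(silyloxy)butadiene made from acacetin and a 5-bromo-2-arylpyran-4-one whose bromine is installed before ring closure.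

Key step: step 9

Numbering: flavone locants are used. Unprimed locants belong to the 4-methoxyphenyl flavone and double-primed locants to the 4-hydroxyphenyl flavone.
Assumption: the target is drawn without an axial descriptor, so the hindered C8–C6'' axis is made as the racemate.
Design choices: every phenol is masked as a benzyl ether, so one hydrogenolysis ends the route and the 4'-methyl ether is never at risk. The bromine of the pyranone is carried in on the acyclic enone, so its position does not depend on C3/C5 selectivity in an electrophilic bromination.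

Step 1
Reactants: 1 acacetin (5,7-dihydroxy-2-(4-methoxyphenyl)chromen-4-one)
Product: 2 5,7-bis(benzyloxy)-2-(4-methoxyphenyl)chromen-4-one
Conditions: BnBr (3 equiv), K2CO3 (4 equiv), DMF, 80 °C
Reagents that add atoms: benzyl bromide, BrCc1ccccc1
Why: Williamson ether synthesis; heating in a polar aprotic solvent also alkylates the chelated 5-OH, so both phenols are protected in one operation.

Step 2
Reactants: 2 5,7-bis(benzyloxy)-2-(4-methoxyphenyl)chromen-4-one
Product: 3 5,7-bis(benzyloxy)-8-iodo-2-(4-methoxyphenyl)chromen-4-one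
Conditions: NIS (1.1 equiv), TFA (cat.), CH2Cl2/MeCN, 0 °C → rt, dark
Reagents that add atoms: N-iodosuccinimide, O=C1CCC(=O)N1I
Why: Electrophilic aromatic iodination; when both the 5- and 7-oxygens of a flavone are alkylated, ring A is attacked at C8, and C6 is further shielded between two benzyloxy groups.

Step 3
Reactants: 3 5,7-bis(benzyloxy)-8-iodo-2-(4-methoxyphenyl)chromen-4-one; 4 methyl bromoacetate
Product: 6 methyl 2-[5,7-bis(benzyloxy)-2-(4-methoxyphenyl)-4-oxochromen-8-yl]acetate, via Reformatsky reagent 5 (not isolated)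
Conditions: 4 (2.5 equiv), Zn dust, TMSCl (cat.), THF, 40 °C; then 3, Pd2(dba)3 (2.5 mol %), XPhos (10 mol %), THF, 60 °C
Reagents that add atoms: none
Why: Zinc insertion gives the Reformatsky reagent, which enters a Negishi-type alpha-arylation after oxidative addition of the carbon–iodine bond to zerovalent palladium; the nearly neutral zinc enolate leaves the flavone carbonyl alone and the bulky biarylphosphine copes with the two ortho oxygens.

Step 4
Reactants: 6 methyl 2-[5,7-bis(benzyloxy)-2-(4-methoxyphenyl)-4-oxochromen-8-yl]acetate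
Product: 7 methyl 2-[5,7-bis(benzyloxy)-2-(4-methoxyphenyl)-4-oxochromen-8-yl]-3-oxobutanoate
Conditions: LiN(SiMe3)2 (2.2 equiv), THF, −78 °C; AcCl (1.2 equiv), −78 → −20 °C; cold 1 M HCl
Reagents that add atoms: acetyl chloride, CC(=O)Cl
Why: Crossed Claisen-type C-acylation of the lithium ester enolate; the second equivalent of base stores 7 as its enolate, which suppresses proton exchange and double acylation, and this amide base is too weak to metalate the flavone at C3.

Step 5
Reactants: 7 methyl 2-[5,7-bis(benzyloxy)-2-(4-methoxyphenyl)-4-oxochromen-8-yl]-3-oxobutanoate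
Product: 8 methyl (2Z)-2-[5,7-bis(benzyloxy)-2-(4-methoxyphenyl)-4-oxochromen-8-yl]-3-(trimethylsilyloxy)but-2-enoate
Conditions: TMSCl (2 equiv), Et3N (2.2 equiv), toluene, rt; filtration under argon, evaporation
Reagents that add atoms: chlorotrimethylsilane, C[Si](C)(C)Cl
Why: O-silylation of a strongly enolised beta-keto ester with an amine base, the standard first stage towards 1,3-bis(silyloxy)dienes; nothing else in 7 reacts, and the enol ether geometry has no consequence.

Step 6
Reactants: 8 methyl (2Z)-2-[5,7-bis(benzyloxy)-2-(4-methoxyphenyl)-4-oxochromen-8-yl]-3-(trimethylsilyloxy)but-2-enoate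
Product: 9 5,7-bis(benzyloxy)-2-(4-methoxyphenyl)-8-[(1Z)-1-methoxy-1,3-bis(trimethylsilyloxy)buta-1,3-dien-2-yl]chromen-4-one
Conditions: LiN(iPr)2 (1.15 equiv), THF, −78 °C, 1 h; TMSCl (1.3 equiv), −78 → 0 °C; evaporation, dry toluene, filtration; used at once
Reagents that add atoms: chlorotrimethylsilane, C[Si](C)(C)Cl
Why: Gamma-deprotonation of the beta-silyloxy enoate and O-silylation of the dienolate, the standard second stage of 1,3-bis(silyloxy)diene synthesis; the allylic methyl protons are far more acidic than the vinylic C3–H of the flavone, so one equivalent of base at low temperature should suffice.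

Step 7
Reactants: 10 (E)-4-methoxybut-3-en-2-one
Product: 12 (Z)-3-bromo-4-methoxybut-3-en-2-one, via dibromide 11 (not isolated)
Conditions: Br2 (1.0 equiv), CH2Cl2, −78 → 0 °C; then Et3N (1.2 equiv), 0 °C → rt
Reagents that add atoms: bromine, BrBr
Why: Bromine addition to the electron-rich enone followed by E2 loss of HBr (the acidic C3–H and the labile alpha-bromo ether bromide), the usual alpha-bromination of beta-alkoxy enones.

Step 8
Reactants: 12 (Z)-3-bromo-4-methoxybut-3-en-2-one; 13 4-(benzyloxy)benzoyl chloride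
Product: 15 5-bromo-2-[4-(benzyloxy)phenyl]pyran-4-one, via bromo enedione 14 (not isolated)
Conditions: 12 (1.1 equiv), LiN(SiMe3)2 (2.2 equiv), THF, −78 °C; 13 (1.0 equiv), −78 → 0 °C; then 2 M HCl, rt, same flask
Reagents that add atoms: none
Why: Kinetic enolate C-acylation by an acid chloride followed by acid-catalysed oxa-Michael addition and loss of methanol, an established gamma-pyranone synthesis from beta-methoxy enones; the vinylic bromide is inert to the amide base at −78 °C and ends up unambiguously at C5.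

Step 9
Reactants: 9 5,7-bis(benzyloxy)-2-(4-methoxyphenyl)-8-[(1Z)-1-methoxy-1,3-bis(trimethylsilyloxy)buta-1,3-dien-2-yl]chromen-4-one; 15 5-bromo-2-[4-(benzyloxy)phenyl]pyran-4-one
Product: 19 8-{2-[4-(benzyloxy)phenyl]-5,7-dihydroxy-4-oxochromen-6-yl}-5,7-bis(benzyloxy)-2-(4-methoxyphenyl)chromen-4-one, via silyloxypyrylium triflate 16 (not isolated), via conjugate adduct 17 (not isolated), via pyranonyl keto ester 18 (not isolated)
Conditions: 15 (1.3 equiv), TMSOTf (1.3 equiv), CH2Cl2, rt, 1 h; then 9 (1.0 equiv), −78 → 0 °C; then MeOH (6 equiv), 0 °C; then DBU (6 equiv), 0 → 40 °C; 1 M HCl work-up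
Reagents that add atoms: none
Why: Proposed new method: TMSOTf first turns 15 into pyrylium salt 16, and the CH2 terminus of 9 (future C8'') adds to its only unsubstituted oxygen-bearing carbon, C6 (future C8a''), in a vinylogous Mukaiyama–Michael step that gives 17 and releases TMSOTf again. Methanolysis of both silyl ethers and DBU-induced loss of HBr across C4a''–C8a'' restore the pyranone in 18, whose extended enolate (O–C4''=C4a''–C8a''=C8'') attacks the methyl ester carbon (future C5'') through C4a''. Ring A is thus closed in a 6-(enolexo)-exo-trig Dieckmann-type acylation that becomes irreversible once methoxide leaves and the triketone tautomerises to the aromatic 5'',7''-diol. The closest known reaction types are the silyl-triflate-promoted addition of silyl enol ethers and 1,3-bis(silyloxy)dienes to chromones and 4-pyranones, the base dehydrobromination of 3-bromochromanones, the Claisen cyclisation of 3,5,7-triketo esters to acylphloroglucinols, and the cycloaddition–aromatisation of trioxygenated dienes with halogenated quinones. No stereocentre remains in 19, because the centre formed at C8a'' in 17 is erased and the hindered C8–C6'' axis arises as the racemate. Orientation is secured because C2 of the diene is blocked by the flavonyl group and C2 of 16 by its aryl group, the bromine marks C4a'' and supplies the oxidation level needed for aromatisation, and forming 16 beforehand keeps the silyl cation off the flavone carbonyl of 9, whose own C2 is aryl-blocked.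

Step 10
Reactants: 19 8-{2-[4-(benzyloxy)phenyl]-5,7-dihydroxy-4-oxochromen-6-yl}-5,7-bis(benzyloxy)-2-(4-methoxyphenyl)chromen-4-one
Product: 20 8-[5,7-dihydroxy-2-(4-hydroxyphenyl)-4-oxochromen-6-yl]-5,7-dihydroxy-2-(4-methoxyphenyl)chromen-4-one (target)
Conditions: H2 (1 atm), 10% Pd/C, THF/MeOH, rt
Reagents that add atoms: none
Why: Catalytic hydrogenolysis of three aryl benzyl ethers; the aryl methyl ether is untouched and the conjugated C2–C3 double bonds of flavones are not expected to be reduced under a balloon of hydrogen at room temperature.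

Compound list
1 | acacetin, 5,7-dihydroxy-2-(4-methoxyphenyl)chromen-4-one | COc1ccc(cc1)-c1cc(=O)c2c(O)cc(O)cc2o1 | starting material
2 | 5,7-bis(benzyloxy)-2-(4-methoxyphenyl)chromen-4-one | COc1ccc(cc1)-c1cc(=O)c2c(OCc3ccccc3)cc(OCc3ccccc3)cc2o1 | intermediate
3 | 5,7-bis(benzyloxy)-8-iodo-2-(4-methoxyphenyl)chromen-4-one | COc1ccc(cc1)-c1cc(=O)c2c(OCc3ccccc3)cc(OCc3ccccc3)c(I)c2o1 | intermediate
4 | methyl bromoacetate | COC(=O)CBr | starting material
5 | bromo(2-methoxy-2-oxoethyl)zinc, Reformatsky reagent (formed in the flask) | COC(=O)C[Zn]Br | intermediate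
6 | methyl 2-[5,7-bis(benzyloxy)-2-(4-methoxyphenyl)-4-oxochromen-8-yl]acetate | COC(=O)Cc1c(OCc2ccccc2)cc(OCc2ccccc2)c2c(=O)cc(-c3ccc(OC)cc3)oc12 | intermediate
7 | methyl 2-[5,7-bis(benzyloxy)-2-(4-methoxyphenyl)-4-oxochromen-8-yl]-3-oxobutanoate (racemic, enolisable centre) | COC(=O)C(C(C)=O)c1c(OCc2ccccc2)cc(OCc2ccccc2)c2c(=O)cc(-c3ccc(OC)cc3)oc12 | intermediate
8 | methyl (2Z)-2-[5,7-bis(benzyloxy)-2-(4-methoxyphenyl)-4-oxochromen-8-yl]-3-(trimethylsilyloxy)but-2-enoate (drawn Z, geometry without consequence) | C/C(O[Si](C)(C)C)=C(/C(=O)OC)c1c(OCc2ccccc2)cc(OCc2ccccc2)c2c(=O)cc(-c3ccc(OC)cc3)oc12 | intermediate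
9 | 5,7-bis(benzyloxy)-2-(4-methoxyphenyl)-8-[(1Z)-1-methoxy-1,3-bis(trimethylsilyloxy)buta-1,3-dien-2-yl]chromen-4-one (drawn Z, geometry without consequence) | CO/C(O[Si](C)(C)C)=C(/C(=C)O[Si](C)(C)C)c1c(OCc2ccccc2)cc(OCc2ccccc2)c2c(=O)cc(-c3ccc(OC)cc3)oc12 | intermediate
10 | (E)-4-methoxybut-3-en-2-one | CO/C=C/C(C)=O | starting material
11 | 3,4-dibromo-4-methoxybutan-2-one (diastereomer mixture, formed in the flask) | COC(Br)C(Br)C(C)=O | intermediate
12 | (Z)-3-bromo-4-methoxybut-3-en-2-one | CO/C=C(\Br)C(C)=O | intermediate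
13 | 4-(benzyloxy)benzoyl chloride | O=C(Cl)c1ccc(OCc2ccccc2)cc1 | starting material
14 | (4Z)-1-[4-(benzyloxy)phenyl]-4-bromo-5-methoxypent-4-ene-1,3-dione (formed in the flask) | CO/C=C(\Br)C(=O)CC(=O)c1ccc(OCc2ccccc2)cc1 | intermediate
15 | 5-bromo-2-[4-(benzyloxy)phenyl]pyran-4-one | O=c1cc(-c2ccc(OCc3ccccc3)cc2)occ1Br | intermediate
16 | 2-[4-(benzyloxy)phenyl]-5-bromo-4-(trimethylsilyloxy)pyrylium triflate (formed in the flask) | C[Si](C)(C)Oc1cc(-c2ccc(OCc3ccccc3)cc2)[o+]cc1Br.[O-]S(=O)(=O)C(F)(F)F | intermediate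
17 | methyl 4-{6-[4-(benzyloxy)phenyl]-3-bromo-4-(trimethylsilyloxy)-2H-pyran-2-yl}-2-[5,7-bis(benzyloxy)-2-(4-methoxyphenyl)-4-oxochromen-8-yl]-3-(trimethylsilyloxy)but-2-enoate (racemic, enol ether geometry not fixed, formed in the flask) | COC(=O)C(=C(CC1OC(=CC(O[Si](C)(C)C)=C1Br)c1ccc(OCc2ccccc2)cc1)O[Si](C)(C)C)c1c(OCc2ccccc2)cc(OCc2ccccc2)c2c(=O)cc(-c3ccc(OC)cc3)oc12 | intermediate
18 | methyl 4-{6-[4-(benzyloxy)phenyl]-4-oxopyran-2-yl}-2-[5,7-bis(benzyloxy)-2-(4-methoxyphenyl)-4-oxochromen-8-yl]-3-oxobutanoate (racemic, enolisable centre, formed in the flask) | COC(=O)C(C(=O)Cc1cc(=O)cc(-c2ccc(OCc3ccccc3)cc2)o1)c1c(OCc2ccccc2)cc(OCc2ccccc2)c2c(=O)cc(-c3ccc(OC)cc3)oc12 | intermediate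
19 | 8-{2-[4-(benzyloxy)phenyl]-5,7-dihydroxy-4-oxochromen-6-yl}-5,7-bis(benzyloxy)-2-(4-methoxyphenyl)chromen-4-one (racemic axis) | O=c1cc(-c2ccc(OCc3ccccc3)cc2)oc2cc(O)c(c(O)c12)-c1c(OCc2ccccc2)cc(OCc2ccccc2)c2c(=O)cc(-c3ccc(OC)cc3)oc12 | intermediate
20 | 8-[5,7-dihydroxy-2-(4-hydroxyphenyl)-4-oxochromen-6-yl]-5,7-dihydroxy-2-(4-methoxyphenyl)chromen-4-one (racemic axis) | COc1ccc(-c2cc(=O)c3c(O)cc(O)c(-c4c(O)cc5oc(-c6ccc(O)cc6)cc(=O)c5c4O)c3o2)cc1 | target

Total step count: 10. Longest linear sequence: 8 (steps 1–6, 9, 10).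

Steps most likely to fail

**Step 9.**
- The sequence may stall after the first C–C bond.
- The liberated keto ester enolate may displace bromide, through its oxygen or through C8'', faster than HBr is lost.
- The side chain may be cut by retro-Claisen cleavage.
- Adventitious acid may protonate the diene before it adds.

The fallback sets out from 3 and comes back at 20, using known cross-coupling chemistry only. Miyaura borylation of 3 (B2pin2, PdCl2(dppf), KOAc, dioxane, 90 °C) gives the flavone 8-pinacolboronate F1. In parallel, commercial apigenin is benzylated at the two unchelated phenols (BnBr, K2CO3, acetone, reflux) to give 7,4'-di-O-benzylapigenin F2. Iodination next to the free chelated 5-OH (BnNMe3·ICl2, CaCO3, CH2Cl2/MeOH) gives the 6-iodide F3. Benzylation of the 5-OH (BnBr, K2CO3, DMF, 80 °C) then gives the tribenzyl 6-iodide F4. Suzuki–Miyaura coupling of F1 and F4 (Pd(OAc)2, SPhos, K3PO4, toluene/water, 100 °C) gives the pentabenzyl biflavone F5, and hydrogenolysis as in step 10 gives 20.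

**Step 6.**
- Metalation at C3 of the flavone may compete with gamma-deprotonation.
- Silylation may occur on the gamma-carbon in place of oxygen.
- The ketene acetal may hydrolyse during salt removal.

The fallback sets out from 7 and comes back at 9. It replaces the lithium amide by soft enolisation with TMSOTf (2.5 equiv) and Et3N (3 equiv) in Et2O/CH2Cl2 at 0 °C. This is the one-flask amine/silyl triflate route from 1,3-dicarbonyl compounds to 1,3-bis(silyloxy)dienes. It passes through 8 in the flask, and the ammonium triflate separates as a second phase. No new compound is made (entry F0).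

**Step 8.**
- The brominated enolate may decompose or self-condense before it is acylated.
- It may be acylated on oxygen.

The fallback sets out from 10 and 13 and comes back at 15, with the bromine introduced last.
- The bromine-free enolate of 10 (LiN(SiMe3)2, THF, −78 °C) is acylated with 13 to give the methoxy enedione F6.
- Acid closes this to 2-[4-(benzyloxy)phenyl]pyran-4-one F7.
- Br2 in CH2Cl2 adds to the unsubstituted, chromone-like C5–C6 double bond to give the 2,3-dibromo-2,3-dihydropyranone F8.
- Et3N removes HBr to give 15.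

The aryl-conjugated and more hindered C2–C3 double bond should react more slowly, as flavones do compared with chromones.

Further compounds
F1 | step 9 | 5,7-bis(benzyloxy)-2-(4-methoxyphenyl)-8-(4,4,5,5-tetramethyl-1,3,2-dioxaborolan-2-yl)chromen-4-one | COc1ccc(cc1)-c1cc(=O)c2c(OCc3ccccc3)cc(OCc3ccccc3)c(B3OC(C)(C)C(C)(C)O3)c2o1
F2 | step 9 | 7-(benzyloxy)-2-[4-(benzyloxy)phenyl]-5-hydroxychromen-4-one | O=c1cc(-c2ccc(OCc3ccccc3)cc2)oc2cc(OCc3ccccc3)cc(O)c12
F3 | step 9 | 7-(benzyloxy)-2-[4-(benzyloxy)phenyl]-5-hydroxy-6-iodochromen-4-one | O=c1cc(-c2ccc(OCc3ccccc3)cc2)oc2cc(OCc3ccccc3)c(I)c(O)c12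
F4 | step 9 | 5,7-bis(benzyloxy)-2-[4-(benzyloxy)phenyl]-6-iodochromen-4-one | O=c1cc(-c2ccc(OCc3ccccc3)cc2)oc2cc(OCc3ccccc3)c(I)c(OCc3ccccc3)c12
F5 | step 9 | 8-{5,7-bis(benzyloxy)-2-[4-(benzyloxy)phenyl]-4-oxochromen-6-yl}-5,7-bis(benzyloxy)-2-(4-methoxyphenyl)chromen-4-one (racemic axis) | O=c1cc(-c2ccc(OCc3ccccc3)cc2)oc2cc(OCc3ccccc3)c(c(OCc3ccccc3)c12)-c1c(OCc2ccccc2)cc(OCc2ccccc2)c2c(=O)cc(-c3ccc(OC)cc3)oc12
F0 | step 6 | none | none
F6 | step 8 | (4E)-1-[4-(benzyloxy)phenyl]-5-methoxypent-4-ene-1,3-dione | CO/C=C/C(=O)CC(=O)c1ccc(OCc2ccccc2)cc1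
F7 | step 8 | 2-[4-(benzyloxy)phenyl]pyran-4-one | O=c1ccoc(-c2ccc(OCc3ccccc3)cc2)c1
F8 | step 8 | 6-[4-(benzyloxy)phenyl]-2,3-dibromo-2,3-dihydropyran-4-one (diastereomer mixture) | O=C1C=C(OC(Br)C1Br)c1ccc(OCc2ccccc2)cc1
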